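## Retrosynthetic overview

1. Target 18 ⇐ tris-MOM ether 17 by acetal cleavage; ring B is bought as 2,4,6-trihydroxybenzaldehyde.
2. 17 ⇐ one-flask double annulation of hydroxy ketone 13, ketene dithioacetal 7 and CDI: the C4a–C8a and O1–C8a bonds close ring C first, then the C6–C5 and C5–C4a bonds close ring A.
3. 13 ⇐ aldehyde 9 by Brown allylboration (sets C2) and Wacker oxidation.
4. 7 ⇐ (R)-limonene by ring ozonolysis, isopropylidene Wittig and kinetic CS2/MeI capture; the lavandulyl stereocentre is the limonene stereocentre.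

Assumption: the target is read as the (2S)-flavanone carrying a (2S)-5-methyl-2-(prop-1-en-2-yl)hex-4-enyl group at C6; commercial (R)-(+)-limonene (about 98% ee) sets the side-chain purity.

## Route

Step 1
Reactants: 1 (R)-(+)-limonene
Product: 3 (3R)-6-oxo-3-(prop-1-en-2-yl)heptanal, via secondary ozonide 2 (not isolated)
Conditions: O3 (1.0 equiv), CH2Cl2, −78 °C; then Me2S, −78 °C → rt
Reagents that add atoms: ozone, [O-][O+]=O
Why: Chemoselective ozonolysis, because the trisubstituted ring alkene is much more electron-rich than the 1,1-disubstituted isopropenyl group; the stereocentre is beta to both new carbonyls and is carried through unchanged.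

Step 2
Reactants: 3 (3R)-6-oxo-3-(prop-1-en-2-yl)heptanal; 4 isopropyltriphenylphosphonium iodide
Product: 6 (5R)-8-methyl-5-(prop-1-en-2-yl)non-7-en-2-one, via isopropylidenetriphenylphosphorane 5 (not isolated)
Conditions: KN(SiMe3)2, THF, 0 °C; then 3, −78 → 0 °C
Reagents that add atoms: none
Why: Wittig olefination, in which the non-stabilised ylide reacts with the aldehyde far faster than with the methyl ketone at low temperature and so completes the prenyl arm of the lavandulyl unit.

Step 3
Reactants: 6 (5R)-8-methyl-5-(prop-1-en-2-yl)non-7-en-2-one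
Product: 7 (6R)-9-methyl-1,1-bis(methylsulfanyl)-6-(prop-1-en-2-yl)deca-1,8-dien-3-one
Conditions: LiN(SiMe3)2 (2.2 equiv), THF, −78 °C; CS2, −78 → 0 °C; MeI, 0 °C → rt
Reagents that add atoms: carbon disulfide, S=C=S; iodomethane, CI
Why: α-Oxo ketene dithioacetal synthesis, in which the kinetic methyl-side enolate adds to CS2 and the dithiocarboxylate is deprotonated again and S-methylated twice, giving a one-carbon double electrophile at the future C8a.

Step 4
Reactants: 8 2,4,6-trihydroxybenzaldehyde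
Product: 9 2,4,6-tris(methoxymethoxy)benzaldehyde
Conditions: NaH, MOMCl, DMF, 0 °C → rt
Reagents that add atoms: chloromethyl methyl ether, COCCl
Why: O-Alkylation of the three phenoxides (MOM protection), giving ethers that tolerate the borane, the Pd/Cu oxidation and the amide bases used later.

Step 5
Reactants: 9 2,4,6-tris(methoxymethoxy)benzaldehyde; 10 (−)-B-allyldiisopinocampheylborane
Product: 12 (1S)-1-[2,4,6-tris(methoxymethoxy)phenyl]but-3-en-1-ol, via borinate ester 11 (not isolated)
Conditions: 10 (1 M in pentane), Et2O, −78 °C; then NaOH, H2O2, 0 °C → rt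
Reagents that add atoms: none
Why: Brown asymmetric allylboration through a chair transition state, in which the isopinocampheyl groups derived from (+)-α-pinene deliver allyl to the Si face of the aldehyde and set the benzylic carbinol (future C2) as S.

Step 6
Reactants: 12 (1S)-1-[2,4,6-tris(methoxymethoxy)phenyl]but-3-en-1-ol
Product: 13 (4S)-4-hydroxy-4-[2,4,6-tris(methoxymethoxy)phenyl]butan-2-one
Conditions: PdCl2 (10 mol%), CuCl (1 equiv), O2 (1 atm), DMF/H2O 7:1, rt
Reagents that add atoms: water, O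
Why: Tsuji–Wacker oxidation, in which Markovnikov hydroxypalladation of the terminal alkene gives the methyl ketone without touching the carbinol centre.

Step 7
Reactants: 13 (4S)-4-hydroxy-4-[2,4,6-tris(methoxymethoxy)phenyl]butan-2-one; 7 (6R)-9-methyl-1,1-bis(methylsulfanyl)-6-(prop-1-en-2-yl)deca-1,8-dien-3-one
Product: 17 (2S)-5,7-dihydroxy-6-[(2S)-5-methyl-2-(prop-1-en-2-yl)hex-4-en-1-yl]-2-[2,4,6-tris(methoxymethoxy)phenyl]-2,3-dihydro-4H-chromen-4-one, via open-chain thioenol ether 14 (not isolated), via dihydropyranone 15 (not isolated), via acyl imidazole 16 (not isolated)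
Conditions: LiN(i-Pr)2 (2.1 equiv), THF/DMPU, −78 °C; 7, −78 → 0 °C; LiN(i-Pr)2 (2.2 equiv), −78 °C; CDI, −78 → 0 °C; AcOH
Reagents that add atoms: 1,1'-carbonyldiimidazole (CDI), O=C(n1ccnc1)n1ccnc1
Why: Proposed new method: the alkoxide–enolate dianion of 13 attacks the single dithioacetal carbon of 7 twice by addition–elimination (enolate carbon, then alkoxide), which closes the 2,3-dihydro-4H-pyran-4-one with O1 fixed on C8a and the preset (S) C–O bond never broken; the side chain is then taken to its dianion, the terminal carbanion (C6) is acylated by CDI, and C4a of the remaining extended enolate attacks the acyl imidazole (the only six-membered closure available, since the enol oxygen is locked in ring C), so tautomerisation gives the phloroglucinol ring with lavandulyl at C6 by construction and no new stereocentre; the closest known chemistry is the Junjappa–Ila and Potts addition–elimination annulation of α-oxo ketene dithioacetals (including 2-(methylthio)chromone formation), Weiler-type acylation of 1,3-dicarbonyl dianions and Harris-type Claisen closure of polycarbonyl chains to acylphloroglucinols.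

Step 8
Reactants: 17 (2S)-5,7-dihydroxy-6-[(2S)-5-methyl-2-(prop-1-en-2-yl)hex-4-en-1-yl]-2-[2,4,6-tris(methoxymethoxy)phenyl]-2,3-dihydro-4H-chromen-4-one
Product: 18 (2S)-5,7-dihydroxy-6-[(2S)-5-methyl-2-(prop-1-en-2-yl)hex-4-en-1-yl]-2-(2,4,6-trihydroxyphenyl)-2,3-dihydro-4H-chromen-4-one
Conditions: ZnBr2 (3 equiv), n-PrSH (6 equiv), CH2Cl2, 0 °C, 15 min
Reagents that add atoms: none
Why: Lewis acid/thiol acetal cleavage, in which ZnBr2 activates each MOM oxygen and the thiol traps the methoxymethyl cation, under conditions short and cold enough to spare the lavandulyl alkenes and both stereocentres.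

## Compound list

1 | (R)-(+)-limonene, (4R)-1-methyl-4-(prop-1-en-2-yl)cyclohex-1-ene | CC1=CC[C@@H](CC1)C(C)=C | starting material
2 | (4R)-1-methyl-4-(prop-1-en-2-yl)-7,8,9-trioxabicyclo[4.2.1]nonane (ozonide, mixture at the acetal carbons) | CC12OOC(O1)C[C@@H](CC2)C(C)=C | intermediate
3 | (3R)-6-oxo-3-(prop-1-en-2-yl)heptanal | O=CC[C@@H](CCC(C)=O)C(C)=C | intermediate
4 | isopropyltriphenylphosphonium iodide | CC(C)[P+](c1ccccc1)(c1ccccc1)c1ccccc1.[I-] | starting material
5 | isopropylidenetriphenylphosphorane | CC(C)=P(c1ccccc1)(c1ccccc1)c1ccccc1 | intermediate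
6 | (5R)-8-methyl-5-(prop-1-en-2-yl)non-7-en-2-one | CC(C)=CC[C@@H](CCC(C)=O)C(C)=C | intermediate
7 | (6R)-9-methyl-1,1-bis(methylsulfanyl)-6-(prop-1-en-2-yl)deca-1,8-dien-3-one | CC(C)=CC[C@@H](CCC(=O)C=C(SC)SC)C(C)=C | intermediate
8 | 2,4,6-trihydroxybenzaldehyde | O=Cc1c(O)cc(O)cc1O | starting material
9 | 2,4,6-tris(methoxymethoxy)benzaldehyde | O=Cc1c(OCOC)cc(OCOC)cc1OCOC | intermediate
10 | (−)-B-allyldiisopinocampheylborane (from (+)-α-pinene) | C=CCB([C@@H]1C[C@@H]2C[C@@H](C2(C)C)[C@H]1C)[C@@H]1C[C@@H]2C[C@@H](C2(C)C)[C@H]1C | starting material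
11 | diisopinocampheylborinate of (1S)-1-[2,4,6-tris(methoxymethoxy)phenyl]but-3-en-1-ol | C=CC[C@H](OB([C@@H]1C[C@@H]2C[C@@H](C2(C)C)[C@H]1C)[C@@H]1C[C@@H]2C[C@@H](C2(C)C)[C@H]1C)c1c(OCOC)cc(OCOC)cc1OCOC | intermediate
12 | (1S)-1-[2,4,6-tris(methoxymethoxy)phenyl]but-3-en-1-ol | C=CC[C@H](O)c1c(OCOC)cc(OCOC)cc1OCOC | intermediate
13 | (4S)-4-hydroxy-4-[2,4,6-tris(methoxymethoxy)phenyl]butan-2-one | CC(=O)C[C@H](O)c1c(OCOC)cc(OCOC)cc1OCOC | intermediate
14 | (1S,10R)-1-hydroxy-13-methyl-5-(methylsulfanyl)-10-(prop-1-en-2-yl)-1-[2,4,6-tris(methoxymethoxy)phenyl]tetradeca-4,12-diene-3,7-dione | C=C(C)[C@@H](CC=C(C)C)CCC(=O)CC(SC)=CC(=O)C[C@H](O)c1c(OCOC)cc(OCOC)cc1OCOC | intermediate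
15 | (2S)-6-[(5R)-8-methyl-2-oxo-5-(prop-1-en-2-yl)non-7-en-1-yl]-2-[2,4,6-tris(methoxymethoxy)phenyl]-2,3-dihydro-4H-pyran-4-one | C=C(C)[C@@H](CC=C(C)C)CCC(=O)CC1=CC(=O)C[C@@H](c2c(OCOC)cc(OCOC)cc2OCOC)O1 | intermediate
16 | (2S)-6-[3-(1H-imidazole-1-carbonyl)-8-methyl-2-oxo-5-(prop-1-en-2-yl)non-7-en-1-yl]-2-[2,4,6-tris(methoxymethoxy)phenyl]-2,3-dihydro-4H-pyran-4-one (side-chain centre as in 6; new centre unassigned) | C=C(C)[C@@H](CC=C(C)C)CC(C(=O)n1ccnc1)C(=O)CC1=CC(=O)C[C@@H](c2c(OCOC)cc(OCOC)cc2OCOC)O1 | intermediate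
17 | (2S)-5,7-dihydroxy-6-[(2S)-5-methyl-2-(prop-1-en-2-yl)hex-4-en-1-yl]-2-[2,4,6-tris(methoxymethoxy)phenyl]-2,3-dihydro-4H-chromen-4-one | C=C(C)[C@@H](CC=C(C)C)Cc1c(O)cc2c(c1O)C(=O)C[C@@H](c1c(OCOC)cc(OCOC)cc1OCOC)O2 | intermediate
18 | (2S)-5,7-dihydroxy-6-[(2S)-5-methyl-2-(prop-1-en-2-yl)hex-4-en-1-yl]-2-(2,4,6-trihydroxyphenyl)-2,3-dihydro-4H-chromen-4-one | C=C(C)[C@@H](CC=C(C)C)Cc1c(O)cc2c(c1O)C(=O)C[C@@H](c1c(O)cc(O)cc1O)O2 | target

## Step count and risks

Total steps: 8. Longest linear sequence: 5 steps (4, 5, 6, 7, 8 from compound 8; equally 1, 2, 3, 7, 8 from compound 1).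

Steps most likely to fail:

Step 7. The lithium enolate of 13 may add to the carbonyl of 7 instead of the dithioacetal carbon, the aldolate of 13 may undergo retro-aldol cleavage, or the CDI stage may acylate at oxygen. The fallback sets out from 13 and 6 and comes back at 17, forming the two rings in separate steps. Compound 13 is treated with LiN(SiMe3)2, CS2 and MeI to give the ketene dithioacetal F1, whose hydroxyl displaces one methylthio group on warming with K2CO3 to give the cyclic ketene O,S-acetal F2 (the 2-(methylthio)chromone type of closure). The kinetic lithium enolate of 6 then displaces the remaining methylthio group to give 15, which is isolated. LiN(i-Pr)2 and Boc2O carboxylate the side chain of 15 at C6 to the tert-butyl β-keto ester F3. Heating F3 in toluene at 110 °C releases the acylketene, which closes ring A by 6π-electrocyclisation and tautomerises to 17.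

Step 6. The β-hydroxy ketone carries a very electron-rich benzylic alcohol and may dehydrate under the slightly acidic Pd/Cu chloride medium, and some aldehyde regioisomer is possible. The fallback sets out from 9 and comes back at 13. Brown methallylboration of 9 with (−)-B-methallyldiisopinocampheylborane gives the methallyl carbinol F4 with the same facial sense. Buffered Lemieux–Johnson cleavage of its 1,1-disubstituted alkene (OsO4 cat., NaIO4, 2,6-lutidine, dioxane/H2O) then gives 13 without acid.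

Step 8. The free 2',4',6'-trihydroxyphenyl flavanone can ionise at C2 (epimerisation) and the lavandulyl alkene can cyclise onto a neighbouring phenol if the Lewis acid is too strong or the contact too long. The fallback sets out from 17 and comes back at 18. TMSOTf with 2,2'-bipyridyl in CH2Cl2 at 0 °C converts the aryl MOM ethers and the free phenols into trimethylsilyl ethers, giving the pentakis(trimethylsilyl) ether F5. Neutral methanolysis of F5 (MeOH, rt) then gives 18 without any Brønsted or Lewis acid present on the free polyphenol.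

Further compounds
F1 | step 7 | (5S)-5-hydroxy-1,1-bis(methylsulfanyl)-5-[2,4,6-tris(methoxymethoxy)phenyl]pent-1-en-3-one | CSC(SC)=CC(=O)C[C@H](O)c1c(OCOC)cc(OCOC)cc1OCOC
F2 | step 7 | (2S)-6-(methylsulfanyl)-2-[2,4,6-tris(methoxymethoxy)phenyl]-2,3-dihydro-4H-pyran-4-one | CSC1=CC(=O)C[C@@H](c2c(OCOC)cc(OCOC)cc2OCOC)O1
F3 | step 7 | tert-butyl 7-methyl-2-{[(2S)-4-oxo-2-[2,4,6-tris(methoxymethoxy)phenyl]-3,4-dihydro-2H-pyran-6-yl]acetyl}-4-(prop-1-en-2-yl)oct-6-enoate (side-chain centre as in 6) | C=C(C)[C@@H](CC=C(C)C)CC(C(=O)OC(C)(C)C)C(=O)CC1=CC(=O)C[C@@H](c2c(OCOC)cc(OCOC)cc2OCOC)O1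
F4 | step 6 | (1S)-3-methyl-1-[2,4,6-tris(methoxymethoxy)phenyl]but-3-en-1-ol | C=C(C)C[C@H](O)c1c(OCOC)cc(OCOC)cc1OCOC
F5 | step 8 | (2S)-6-[(2S)-5-methyl-2-(prop-1-en-2-yl)hex-4-en-1-yl]-5,7-bis(trimethylsilyloxy)-2-[2,4,6-tris(trimethylsilyloxy)phenyl]-2,3-dihydro-4H-chromen-4-one | C=C(C)[C@@H](CC=C(C)C)Cc1c(O[Si](C)(C)C)cc2c(c1O[Si](C)(C)C)C(=O)C[C@@H](c1c(O[Si](C)(C)C)cc(O[Si](C)(C)C)cc1O[Si](C)(C)C)O2
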